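## Structural features

Ainsliadimer A is a heptacyclic bis-guaianolide. Each half is a cyclopentane fused cis (C1–C5) to a cycloheptane that carries a trans-fused α-methylene γ-lactone (C6–C7) and an exocyclic C10=C14 methylene. The halves are joined by a central cyclopentane C3–C4–C15–C15'–C4' (guaianolide numbering; unprimed = diol half, primed = keto half; α = face of H-1 and H-5). This central ring is fused to ring A of the diol half along C3–C4 and spiro-linked through C4' to the five-membered ring of the keto half, so C3, C4 and C4' are three contiguous fully substituted carbons. There are eleven stereocentres: C1–C5–C6–C7 and its primed copy have the same configuration (H-1α, H-5α, H-6β, H-7α), and in the triad C3/C4/C4' both hydroxyls are α and cis (they sit on the fusion bond of a bicyclo[3.3.0]octane), with C3' on the same face. Fragile groups are the two α-methylene lactones (Michael acceptors), the two exocyclic methylenes, the β-hydroxy ketone C3(OH)–C4'–C3'(=O) (retro-aldol) and the tertiary cis-diol. The real difficulty is the congested C3/C4/C4' cluster and the need to bond two identical halves to it in different ways (C2–C3 on one side, C3'–C4' on the other). The key step exploits that the central ring is a masked cyclopentanone: C3 is the carbonyl carbon, and its α-carbons C4 and C4' each carry the ring-fusion carbon (C5 or C5') of the same seven-membered lactone.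

## Logic of the disconnections

**35 ⇒ 34 ⇒ 31.** The C3' carbonyl is taken back to a carbinol, and the exocyclic C11=C13 and C11'=C13' bonds are cut. The α-methylene lactones and the β-hydroxy ketone are the most sensitive groups and come last. Keeping C3' as an alcohol means no ketone enolate competes with the lactone enolates and no retro-aldol path exists under base. Gain: 31 has no Michael acceptor and no ketone. Demand: lactone enolates must form next to three alkoxides, and the last oxidation must spare the tertiary cis-diol.

**31 ⇒ 30 ⇒ 29.** The C10=C14 and C10'=C14' bonds are cut back to ketones, and these to ketals. The exocyclic alkenes may only appear after the dihydroxylation, which would otherwise attack them. Methylenating at a stage where C3 is a carbinol and C3' an alcohol removes any choice between ketones. Demand: a non-basic methylenation that does not epimerize C1/C1'.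

**29 ⇒ 27.** The C3–O and C4–O bonds are cut. Both oxygens lie on the fusion bond of a bicyclo[3.3.0]octane and must be cis, so they have to come from a syn addition to C3=C4; an epoxide opened with inversion cannot give this diol. Demand: attack on the α face, and no other alkene in 27.

**27 ⇒ 25 ⇒ 24 ⇒ 23.** The C2–C3 bond (ring A) is cut into an enol triflate carbon (C3) and a primary alkyl carbon (C2). The arm is one carbon too long on this side, so the ester carbon is excised first (acid 24, iodide 25). This avoids decarboxylating a β,γ-unsaturated ester after ring closure, which would risk moving the alkene. Demand: ester cleavage that spares lactones and triflate, and reductive elimination to a strained ring-fusion alkene.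

**23 ⇒ 20.** The C3–O triflate bond is cut. C3 can enolize only toward C4 once C4' is quaternary, but C3' enolizes more easily at C2'. Demand: a transient silyl enol ether at C3' during triflation.

**20 ⇒ 19.** The C4'–C3' bond is cut. The ester arm on C1' sits 1,6 to the C3 carbonyl, so acylation of the C3 enolate through C4' closes a five-membered ring, creates the spiro quaternary centre and differentiates the two identical arms in one step. Demand: irreversibility and the correct rotamer at C4'.

**19 ⇒ 18.** The C10 and C10' ketals are removed retrosynthetically. The ketals keep the two cycloheptanones out of all enolate steps and lock C1 and C1'.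

**18 ⇒ 14 + 2 × 13.** The C4–C5 and C4'–C5' bonds are cut; this is the key disconnection. One five-carbon linchpin and two copies of one enone replace a C35 intermediate; six stereocentres are set. 13 is kept as the methyl ester because the same ester must later be the acyl donor for C3'. Demand: addition anti to the C6 oxygen and kinetic protonation at C1.

**13 ⇒ 10 + 11; 10 ⇒ 9.** The C1–C2 bond is cut to an α-iodo enone and a zinc ester enolate. Enolate alkylation of the enone or of its saturated ketone would not select C1 over C9; halogenation of the enone α-carbon followed by cross-coupling is regiospecific.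

**9 ⇒ 8.** The C10 carbonyl is removed; the allylic methylene remote from the lactone oxygen is the forward oxidation site.

**8 ⇒ 7.** The C1=C5 alkene is cut (ring-closing metathesis). An epoxide-opening entry to this lactone was rejected because carbon nucleophiles open vinyl epoxides at the allylic carbon, which would place the alkene on the wrong side.

**7 ⇒ 5 ⇒ 2 + 3; 2 ⇒ 1.** The vinyl C=C and the C7–C8 bond are cut. C6 comes from 1; C7 is set by conjugate addition of 3 anti to the C6 substituent, which gives the trans lactone directly.

## Other disconnections considered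

**Alternative 1:** The cut is the spiro bond C3–C4'. In the forward direction a zerovalent palladium catalyst (Pd2(dba)3, a bulky phosphine, carbonate or phosphate base) couples a C4' ketone enolate with a C3 enol triflate. This closes the central cyclopentene and gives the 3,4-didehydro-3,4-dideoxy compound A1, which needs only an α-face dihydroxylation of C3=C4.
- In its favour: the nucleophile is a ketone enolate (the most acidic site), the quaternary centre and the central ring form in one catalytic C–C coupling that cannot revert, and the halves arrive fully elaborated.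
- Against it here: two different halves must be made separately and first joined through the unactivated C15–C15' bond. The base-mediated coupling runs in the presence of two α-methylene lactones. The final dihydroxylation must pick the hindered tetrasubstituted alkene of A1 out of five C=C bonds.
- Comparison: on mechanism it is the equal of the chosen ring-A closure (both are palladium cross-couplings onto a C3 enol triflate) and better than the chosen Claisen step, which is reversible in principle. It is also better in the number of steps after the coupling. The chosen plan is better on supply (one enone used twice), on chemoselectivity (its osmylation meets a single alkene) and on overall step economy.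

**Alternative 2:** The cuts are C1–C5, C9–C10, C1'–C5' and C9'–C10'. In the forward direction [Rh(CO)2Cl]2, a monovalent rhodium catalyst, promotes two alkyne–vinylcyclopropane [5+2] cycloadditions on a central cyclopentane and gives the bis(bicyclo[5.3.0]decadiene) A2 with the diol already masked as an acetonide.
- In its favour: four rings and four C–C bonds form in one operation, far more than the chosen key step (no ring, two bonds); here it is clearly the better plan. The C3/C4/C4' triad is settled early on a small ring, away from any other alkene, which is also better than a late osmylation.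
- Against it here: each cycloaddition must set C5 or C5' relative to remote centres. A2 still lacks both lactones, so C6 and C7 (and C1 through protodesilylation of the allylsilane) must be set late on flexible cycloheptadienes, four stereocentres per half. The cyclopentane substrate with two quaternary carbons and two enyne arms is long to make.
- Comparison: it equals the chosen plan in using the twofold symmetry. It is worse in stereochemical risk at C1/C5/C6/C7, which the chosen plan takes from one chiral-pool enone, and probably no shorter after its key step.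

**Alternative 3:** The cuts are C15–C15' and, temporarily, C4–C4'. In the forward direction irradiation near 350 nm dimerizes the enone alkenes of dehydrozaluzanin C A3 head-to-head to the dispiro cyclobutane A4. The sacrificial C4–C4' bond must then be cleaved to a bis-enolate equivalent, C4 hydroxylated and C4' joined to C3 by aldol addition.
- In its favour: both halves arrive complete with all eight peripheral stereocentres and all four methylenes, without protecting groups. On step economy it is the better plan by a wide margin.
- Against it here: regiochemistry (head-to-head versus head-to-tail) and facial pairing in an enone [2+2] dimerization are hard to steer, and the α-methylene lactones are competing chromophores and radical acceptors. Cleaving C4–C4' reductively leaves the system two electrons below the target, so a stereocontrolled re-oxidation at C4 and a directed aldol remain.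
- Comparison: it equals the chosen plan in exploiting symmetry. Mechanistically a triplet biradical union is less predictable than two polar Michael additions, and the chosen plan never has to make the C15–C15' bond, which it buys with cyclopentanone.

Key step: step 8

Assumption: 1, 3, 11 and 14 are purchased; 18 is carried as a mixture of C4/C4' epimers (trans isomer drawn), because both centres become trigonal in steps 10 and 11.

## Route

Step 1
Reactants: 1 (S)-5-(hydroxymethyl)furan-2(5H)-one
Product: 2 (S)-5-[(tert-butyldimethylsilyloxy)methyl]furan-2(5H)-one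
Conditions: TBSCl, imidazole, CH2Cl2, 0 °C to rt
Reagents that add atoms: tert-butyldimethylsilyl chloride, CC(C)(C)[Si](C)(C)Cl
Why: Standard silylation of a primary alcohol; imidazole is too weak a base to enolize the butenolide, so the stereocentre (later C6) is untouched.

Step 2
Reactants: 2 (S)-5-[(tert-butyldimethylsilyloxy)methyl]furan-2(5H)-one; 3 pent-4-enylmagnesium bromide
Product: 5 (4S,5S)-5-(hydroxymethyl)-4-(pent-4-en-1-yl)dihydrofuran-2(3H)-one, via silyl ether lactone 4 (not isolated)
Conditions: CuBr·SMe2 (10 mol %), THF, −78 to −40 °C; then 1 M HCl, MeOH, rt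
Reagents that add atoms: none
Why: Copper-catalysed conjugate addition of a Grignard reagent to a γ-substituted butenolide; the nucleophile enters anti to the silyloxymethyl group and sets C4 (later C7) trans to the ring oxygen, and acidic methanol then cleaves the primary silyl ether in the same flask.

Step 3
Reactants: 5 (4S,5S)-5-(hydroxymethyl)-4-(pent-4-en-1-yl)dihydrofuran-2(3H)-one
Product: 7 (4S,5R)-4-(pent-4-en-1-yl)-5-vinyldihydrofuran-2(3H)-one, via lactone aldehyde 6 (not isolated)
Conditions: (COCl)2, DMSO, CH2Cl2, −78 °C; Et3N; then Ph3PCH3Br/KN(SiMe3)2 (preformed ylide), THF, −78 to 0 °C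
Reagents that add atoms: methyltriphenylphosphonium bromide, C[P+](c1ccccc1)(c1ccccc1)c1ccccc1.[Br-]
Why: Swern oxidation followed directly by Wittig methylenation; the α-acyloxy aldehyde is not isolated, which limits epimerization next to the lactone oxygen, and any epimerization would in any case favour the trans lactone.

Step 4
Reactants: 7 (4S,5R)-4-(pent-4-en-1-yl)-5-vinyldihydrofuran-2(3H)-one
Product: 8 (3aS,8aS)-3,3a,4,5,6,8a-hexahydro-2H-cyclohepta[b]furan-2-one (trans-fused)
Conditions: second-generation Grubbs catalyst RuCl2(=CHPh)(PCy3)(H2IMes) (5 mol %), CH2Cl2 (5 mM), 40 °C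
Reagents that add atoms: none
Why: Ring-closing metathesis of two monosubstituted alkenes closes the seven-membered ring (C1=C5) with loss of ethene; both stereocentres are already in place, so the trans ring fusion is fixed.

Step 5
Reactants: 8 (3aS,8aS)-3,3a,4,5,6,8a-hexahydro-2H-cyclohepta[b]furan-2-one
Product: 9 (3aS,8aS)-3,3a,4,5-tetrahydro-2H-cyclohepta[b]furan-2,6(8aH)-dione
Conditions: Rh2(cap)4 (cap = caprolactamate, 1 mol %), t-BuOOH, K2CO3, CH2Cl2, rt
Reagents that add atoms: tert-butyl hydroperoxide, CC(C)(C)OO
Why: Allylic C–H oxidation with a dirhodium carboxamidate and t-BuOOH; hydrogen is abstracted at the C10 methylene and not at the acyloxy-deactivated C6–H, and oxygen is taken up at the terminus remote from the lactone oxygen, as in the oxidation of cycloalkenyl esters to 4-acyloxy enones.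

Step 6
Reactants: 9 (3aS,8aS)-3,3a,4,5-tetrahydro-2H-cyclohepta[b]furan-2,6(8aH)-dione
Product: 10 (3aS,8aS)-7-iodo-3,3a,4,5-tetrahydro-2H-cyclohepta[b]furan-2,6(8aH)-dione
Conditions: I2, pyridine, CH2Cl2, 0 °C to rt
Reagents that add atoms: iodine, II
Why: α-Iodination of an enone by iodine and pyridine (conjugate addition of pyridine, iodination of the enolate, elimination); the halogen can only enter C1, which fixes the site of the arm.

Step 7
Reactants: 10 (3aS,8aS)-7-iodo-3,3a,4,5-tetrahydro-2H-cyclohepta[b]furan-2,6(8aH)-dione; 11 methyl bromoacetate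
Product: 13 methyl 2-[(3aS,8aS)-2,6-dioxo-3,3a,4,5,6,8a-hexahydro-2H-cyclohepta[b]furan-7-yl]acetate, via Reformatsky reagent 12 (not isolated)
Conditions: Zn, THF, rt (11 to 12); then 10, Pd(PPh3)4 (5 mol %), THF, 40 °C
Reagents that add atoms: none
Why: Zinc insertion gives the Reformatsky reagent, which is cross-coupled with the α-iodo enone under zerovalent palladium catalysis (Negishi-type coupling of a zinc ester enolate with an alkenyl iodide); oxidative addition into the C–I bond is fast, and the neutral conditions avoid enolate chemistry at C9.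

Step 8
Reactants: 14 cyclopentanone; 13 methyl 2-[(3aS,8aS)-2,6-dioxo-3,3a,4,5,6,8a-hexahydro-2H-cyclohepta[b]furan-7-yl]acetate (two equivalents)
Product: 18 2,5-trans bis-adduct triketone (cyclopentanone C3 whose C4 and C4' are each bonded to C5 of a 10-oxo lactone unit carrying CH2CO2Me on C1; H-1α, H-5α, H-6β, H-7α in both halves), via enamine 15 (not isolated), via mono-adduct enamine 16 (not isolated), via bis-adduct enamine 17 (not isolated)
Conditions: pyrrolidine (1.05 equiv), 4 Å MS, toluene, rt, then evaporation; 13 (2.1 equiv), MeCN, 40 °C; AcOH/NaOAc, H2O, rt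
Reagents that add atoms: water, O
Why: This is a Stork enamine Michael addition run twice: enamine 15 attacks C5 of 13 through C4, proton transfer in the zwitterion regenerates the less substituted enamine 16, which attacks a second molecule of 13 through C4', and buffered hydrolysis of 17 releases the triketone. The closest known reaction is the 2,5-bis-alkylation of the pyrrolidine enamine of cyclopentanone with acrylates and enones. No ring is closed; the bonds C4–C5 and C4'–C5' are made. C5 and C5' are set by approach of the enamine anti to the lactone oxygen on the neighbouring C6, on the face that carries only H-6. C1 and C1' are set when the C10 enol is protonated on the face away from the new, bulky C5 substituent, which leaves the ester arm cis to it (kinetic control; the enamine is preformed and hydrolysed in a buffer, so the ketone does not stand with free amine). C4 and C4' form as an equilibrating mixture with the trans isomer expected to dominate, and neither is needed later. The step needs 1,4- over 1,2-addition, which the soft enamine secures, and double over single addition, which the excess of 13 and regeneration of the enamine on the unsubstituted side secure. The arm CH2 is not acidic enough to be deprotonated under these neutral conditions, so the lactone carboxylate is not eliminated.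

Step 9
Reactants: 18 2,5-trans bis-adduct triketone
Product: 19 bis(ethylene ketal) of 18 at C10 and C10' (C3 ketone free)
Conditions: (Me3SiOCH2)2, Me3SiOTf (10 mol %), CH2Cl2, −78 to −20 °C
Reagents that add atoms: 1,2-bis(trimethylsilyloxy)ethane, C[Si](C)(C)OCCO[Si](C)(C)C
Why: Silyl-transfer ketalization at low temperature, which does not epimerize α-stereocentres; the two cycloheptanones react while the cyclopentanone flanked by two branched α-carbons does not, which removes C10 and C10' from all later enolate chemistry and locks C1 and C1'.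

Step 10
Reactants: 19 bis(ethylene ketal) of 18
Product: 20 spiro diketone (C4' bonded to the new C3' ketone, closing the ring C1'–C2'–C3'–C4'–C5'; spiro[4.4]nonane-1,6-dione core with C3 on the α face of the new ring; unprimed arm still CH2CO2Me)
Conditions: LiN(SiMe3)2 (2.2 equiv), THF, −78 to −20 °C; AcOH, −78 °C
Reagents that add atoms: none
Why: Intramolecular Claisen (Dieckmann-type) C-acylation: the enolate of the only ketone attacks the cis-disposed ester arm through C4' in a 5-exo-trig closure, the bond construction of the classical route to spiro[4.4]nonane-1,6-dione, and excess amide base at low temperature keeps it from reverting. The spiro centre forms from the rotamer that puts the oxygen-bearing enolate terminus C3 next to H-5' and the small C15' methylene next to C6', which is the configuration of the target; the other arm reacts far more slowly because it would have to build a second quaternary centre on the same ketone.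

Step 11
Reactants: 20 spiro diketone
Product: 23 C3 enol triflate (C3=C4) with free C3' ketone, via trimethylsilyl enol ether 21 (not isolated), via silyl enol ether triflate 22 (not isolated)
Conditions: LiN(SiMe3)2 (1.05 equiv), Me3SiCl (1.05 equiv), THF, −78 °C; volatiles removed; KN(SiMe3)2, PhNTf2, THF, −78 to −30 °C; 1 M HCl, 0 °C
Reagents that add atoms: N-phenylbis(trifluoromethanesulfonimide), O=S(=O)(N(c1ccccc1)S(=O)(=O)C(F)(F)F)C(F)(F)F
Why: Kinetic deprotonation with internal silyl quench takes the unhindered C2' methylene and masks C3' as its silyl enol ether; the only remaining ketone, C3, can then enolize only toward C4 and is trapped as the enol triflate, and dilute acid on work-up returns the C3' ketone.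

Step 12
Reactants: 23 C3 enol triflate methyl ester
Product: 24 C3 enol triflate carboxylic acid (unprimed arm CH2CO2H)
Conditions: Me3SnOH, ClCH2CH2Cl, 80 °C; cold 5% HCl wash
Reagents that add atoms: trimethyltin hydroxide, C[Sn](C)(C)O
Why: Trimethyltin hydroxide cleaves methyl esters under neutral conditions, so the enol triflate, the ketals and the quaternary β-diketone-derived centre survive; a lactone that opens recloses on the acidic wash.

Step 13
Reactants: 24 C3 enol triflate carboxylic acid
Product: 25 C3 enol triflate primary iodide (unprimed arm CH2I)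
Conditions: PhI(OAc)2, I2, hν, ClCH2CH2Cl, 70 °C
Reagents that add atoms: iodine, II
Why: Hunsdiecker-type iododecarboxylation through the acyl hypoiodite; the primary C2 radical is trapped by iodine, which removes the surplus ester carbon of the arm before the ring is closed.

Step 14
Reactants: 25 C3 enol triflate primary iodide
Product: 27 ring-A alkene (C2–C3 bond closed, C3=C4, 3'-ketone, C10 and C10' ketals), via alkylzinc iodide 26 (not isolated)
Conditions: Zn, LiCl, THF, 35 °C; then Pd2(dba)3 (5 mol %), SPhos (12 mol %), THF, 55 °C
Reagents that add atoms: none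
Why: Zinc inserts into the primary C–I bond (ketone, lactones and triflate are tolerated), and zerovalent palladium then couples C2 with the C3 enol triflate (intramolecular Negishi coupling) through a six-membered palladacycle, the closure mode of enolate arylations that give indanes; C1 and C5 are untouched, and the cis arm makes ring A cis-fused to the seven-membered ring.

Step 15
Reactants: 27 ring-A alkene
Product: 29 3α,4α-diol 3'-alcohol bis-ketal (C3' carbinol as either epimer), via osmate ester 28 (not isolated)
Conditions: OsO4 (1.1 equiv), pyridine, THF, −20 °C to rt; then NaBH4, EtOH, 0 °C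
Reagents that add atoms: osmium tetroxide, O=[Os](=O)(=O)=O
Why: Stoichiometric osmylation of the only alkene: the β face is blocked by C6 and by C5' with its seven-membered ring, the α face carries only H-5 and the flat C3' carbonyl, so both hydroxyls enter α and cis, as the bicyclo[3.3.0]octane fusion demands. Borohydride cleaves the hindered osmate ester and in the same operation reduces the C3' ketone, which keeps C3' out of the methylenation and enolate steps that follow.

Step 16
Reactants: 29 3α,4α-diol 3'-alcohol bis-ketal
Product: 30 triol 10,10'-diketone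
Conditions: 1 M HCl, THF, rt
Reagents that add atoms: water, O
Why: Acetal hydrolysis in dilute aqueous acid; the tertiary cis-diol and the lactones are stable under these conditions.

Step 17
Reactants: 30 triol 10,10'-diketone
Product: 31 triol with C10=C14 and C10'=C14' methylenes (lactones still without C13)
Conditions: Zn, CH2Br2, TiCl4, THF/CH2Cl2, 0 °C to rt
Reagents that add atoms: dibromomethane, BrCBr
Why: Takai–Lombardo methylenation: the non-basic zinc/titanium reagent converts both ketones into exocyclic methylenes without epimerizing C1 or C1', tolerates free hydroxyl groups and does not attack lactones.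

Step 18
Reactants: 31 bis-methylene triol
Product: 34 3'-deoxo-3'-hydroxy-ainsliadimer A, via bis-Mannich base 32 (not isolated), via bis-ammonium iodide 33 (not isolated)
Conditions: LiN(iPr)2 (7 equiv), THF, −78 °C; CH2=NMe2+ I−, −78 to 0 °C; then MeI, MeOH, rt; then aq. NaHCO3, EtOAc, rt
Reagents that add atoms: N,N-dimethylmethyleneiminium iodide (Eschenmoser's salt), C=[N+](C)C.[I-]
Why: Excess amide base forms the three alkoxides and both lactone enolates, which are aminomethylated by Eschenmoser's salt (Mannich reaction); quaternization and base-induced elimination give the two α-methylene lactones, and since no ketone is present only the lactones are enolized.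

Step 19
Reactants: 34 3'-deoxo-3'-hydroxy-ainsliadimer A
Product: 35 ainsliadimer A
Conditions: IBX, DMSO, rt
Reagents that add atoms: none
Why: IBX oxidizes the secondary C3' alcohol and leaves the tertiary cis-diol, the alkenes and the α-methylene lactones alone; no base is used, so the new β-hydroxy ketone is not exposed to retro-aldol conditions.

## Compound list

1 | (S)-5-(hydroxymethyl)furan-2(5H)-one | OC[C@H]1OC(=O)C=C1 | starting material
2 | (S)-5-[(tert-butyldimethylsilyloxy)methyl]furan-2(5H)-one | CC(C)(C)[Si](C)(C)OC[C@H]1OC(=O)C=C1 | intermediate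
3 | pent-4-enylmagnesium bromide | C=CCCC[Mg]Br | starting material
4 | (4S,5S)-5-[(tert-butyldimethylsilyloxy)methyl]-4-(pent-4-en-1-yl)dihydrofuran-2(3H)-one | C=CCCC[C@H]1CC(=O)O[C@@H]1CO[Si](C)(C)C(C)(C)C | intermediate (not isolated)
5 | (4S,5S)-5-(hydroxymethyl)-4-(pent-4-en-1-yl)dihydrofuran-2(3H)-one | C=CCCC[C@H]1CC(=O)O[C@@H]1CO | intermediate
6 | (2S,3S)-5-oxo-3-(pent-4-en-1-yl)tetrahydrofuran-2-carbaldehyde | C=CCCC[C@H]1CC(=O)O[C@@H]1C=O | intermediate (not isolated)
7 | (4S,5R)-4-(pent-4-en-1-yl)-5-vinyldihydrofuran-2(3H)-one | C=CCCC[C@H]1CC(=O)O[C@@H]1C=C | intermediate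
8 | (3aS,8aS)-3,3a,4,5,6,8a-hexahydro-2H-cyclohepta[b]furan-2-one | C1=C[C@H]2OC(=O)C[C@@H]2CCC1 | intermediate
9 | (3aS,8aS)-3,3a,4,5-tetrahydro-2H-cyclohepta[b]furan-2,6(8aH)-dione | C1=C[C@H]2OC(=O)C[C@@H]2CCC1=O | intermediate
10 | (3aS,8aS)-7-iodo-3,3a,4,5-tetrahydro-2H-cyclohepta[b]furan-2,6(8aH)-dione | IC1=C[C@H]2OC(=O)C[C@@H]2CCC1=O | intermediate
11 | methyl bromoacetate | COC(=O)CBr | starting material
12 | (2-methoxy-2-oxoethyl)zinc bromide | COC(=O)C[Zn]Br | intermediate (not isolated)
13 | methyl 2-[(3aS,8aS)-2,6-dioxo-3,3a,4,5,6,8a-hexahydro-2H-cyclohepta[b]furan-7-yl]acetate | COC(=O)CC1=C[C@H]2OC(=O)C[C@@H]2CCC1=O | intermediate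
14 | cyclopentanone | O=C1CCCC1 | starting material
15 | 1-(cyclopent-1-en-1-yl)pyrrolidine | C1CCN(C1)C1=CCCC1 | intermediate (not isolated)
16 | mono-adduct enamine: 1-(pyrrolidin-1-yl)cyclopentene (C3=C4') bonded at C4 to C5 of the lactone unit of 13 | C1CCN(C1)C2=CCC[C@@H]2[C@H]3[C@@H](CC(=O)OC)C(=O)CC[C@H]4CC(=O)O[C@H]34 | intermediate (not isolated)
17 | bis-adduct enamine: pyrrolidine enamine (C3=C4) of 18 | C1CCN(C1)C2=C([C@H]3[C@@H](CC(=O)OC)C(=O)CC[C@H]4CC(=O)O[C@H]34)CC[C@@H]2[C@H]3[C@@H](CC(=O)OC)C(=O)CC[C@H]4CC(=O)O[C@H]34 | intermediate (not isolated)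
18 | 2,5-trans bis-adduct triketone: cyclopentanone (C3) bonded at C4 and C4' to C5 of two 10-oxo lactone units with CH2CO2Me on C1; H-1α, H-5α, H-6β, H-7α in both | O=C1[C@H](CC[C@@H]1[C@H]2[C@@H](CC(=O)OC)C(=O)CC[C@H]3CC(=O)O[C@H]23)[C@H]2[C@@H](CC(=O)OC)C(=O)CC[C@H]3CC(=O)O[C@H]23 | intermediate
19 | bis(ethylene ketal) of 18 at C10 and C10' | O=C1[C@H](CC[C@@H]1[C@H]2[C@@H](CC(=O)OC)C4(OCCO4)CC[C@H]3CC(=O)O[C@H]23)[C@H]2[C@@H](CC(=O)OC)C4(OCCO4)CC[C@H]3CC(=O)O[C@H]23 | intermediate
20 | spiro diketone: C4'–C3' bond closed (3,3'-dione, spiro at C4'), unprimed CH2CO2Me arm, both ketals | O=C1[C@@H]([C@H]2[C@@H](CC(=O)OC)C6(OCCO6)CC[C@H]3CC(=O)O[C@H]23)CC[C@]12C(=O)C[C@H]3C4(OCCO4)CC[C@H]5CC(=O)O[C@@H]5[C@H]32 | intermediate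
21 | C3' trimethylsilyl enol ether (C2'=C3') of 20 | O=C1[C@@H]([C@H]2[C@@H](CC(=O)OC)C6(OCCO6)CC[C@H]3CC(=O)O[C@H]23)CC[C@]12C(O[Si](C)(C)C)=C[C@H]3C4(OCCO4)CC[C@H]5CC(=O)O[C@@H]5[C@H]32 | intermediate (not isolated)
22 | C3 enol triflate of 21 | FC(F)(F)S(=O)(=O)OC1=C([C@H]2[C@@H](CC(=O)OC)C6(OCCO6)CC[C@H]3CC(=O)O[C@H]23)CC[C@]12C(O[Si](C)(C)C)=C[C@H]3C4(OCCO4)CC[C@H]5CC(=O)O[C@@H]5[C@H]32 | intermediate (not isolated)
23 | C3 enol triflate (C3=C4), 3'-ketone, unprimed CH2CO2Me arm | FC(F)(F)S(=O)(=O)OC1=C([C@H]2[C@@H](CC(=O)OC)C6(OCCO6)CC[C@H]3CC(=O)O[C@H]23)CC[C@]12C(=O)C[C@H]3C4(OCCO4)CC[C@H]5CC(=O)O[C@@H]5[C@H]32 | intermediate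
24 | C3 enol triflate, unprimed CH2CO2H arm | FC(F)(F)S(=O)(=O)OC1=C([C@H]2[C@@H](CC(=O)O)C6(OCCO6)CC[C@H]3CC(=O)O[C@H]23)CC[C@]12C(=O)C[C@H]3C4(OCCO4)CC[C@H]5CC(=O)O[C@@H]5[C@H]32 | intermediate
25 | C3 enol triflate, unprimed CH2I arm | FC(F)(F)S(=O)(=O)OC1=C([C@H]2[C@@H](CI)C6(OCCO6)CC[C@H]3CC(=O)O[C@H]23)CC[C@]12C(=O)C[C@H]3C4(OCCO4)CC[C@H]5CC(=O)O[C@@H]5[C@H]32 | intermediate
26 | alkylzinc iodide from 25 (C2–ZnI) | FC(F)(F)S(=O)(=O)OC1=C([C@H]2[C@@H](C[Zn]I)C6(OCCO6)CC[C@H]3CC(=O)O[C@H]23)CC[C@]12C(=O)C[C@H]3C4(OCCO4)CC[C@H]5CC(=O)O[C@@H]5[C@H]32 | intermediate (not isolated)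
27 | ring-A alkene: heptacyclic skeleton with C3=C4, 3'-ketone, C10 and C10' ethylene ketals, lactones without C13 | C1C(=O)O[C@@H]2[C@@H]3[C@@H](CC4=C3CC[C@]45C(=O)C[C@H]6C8(OCCO8)CC[C@H]7CC(=O)O[C@@H]7[C@H]65)C8(OCCO8)CC[C@@H]12 | intermediate
28 | cyclic 3α,4α-osmate ester of 27, bis(pyridine) adduct | C1C(=O)O[C@@H]2[C@@H]3[C@@H](C[C@@]4(O9)[C@]3(O[Os]9(=O)=O)CC[C@]43C(=O)C[C@H]4C8(OCCO8)CC[C@H]5CC(=O)O[C@@H]5[C@H]43)C8(OCCO8)CC[C@@H]12.c1ccncc1.c1ccncc1 | intermediate (not isolated)
29 | 3α,4α-diol 3'-alcohol (C3' unassigned), C10 and C10' ketals | C1C(=O)O[C@@H]2[C@@H]3[C@@H](C[C@@]4(O)[C@]3(O)CC[C@]43C(O)C[C@H]4C8(OCCO8)CC[C@H]5CC(=O)O[C@@H]5[C@H]43)C8(OCCO8)CC[C@@H]12 | intermediate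
30 | triol 10,10'-diketone | C1C(=O)O[C@@H]2[C@@H]3[C@@H](C[C@@]4(O)[C@]3(O)CC[C@]43C(O)C[C@H]4C(=O)CC[C@H]5CC(=O)O[C@@H]5[C@H]43)C(=O)CC[C@@H]12 | intermediate
31 | triol with C10=C14 and C10'=C14' (3'-deoxo-3'-hydroxy-13,13'-dinor-ainsliadimer A) | C1C(=O)O[C@@H]2[C@@H]3[C@@H](C[C@@]4(O)[C@]3(O)CC[C@]43C(O)C[C@H]4C(=C)CC[C@H]5CC(=O)O[C@@H]5[C@H]43)C(=C)CC[C@@H]12 | intermediate
32 | bis-Mannich base: 31 with CH2NMe2 on C11 and C11' | CN(C)CC1C(=O)O[C@@H]2[C@@H]3[C@@H](C[C@@]4(O)[C@]3(O)CC[C@]43C(O)C[C@H]4C(=C)CC[C@H]5C(CN(C)C)C(=O)O[C@@H]5[C@H]43)C(=C)CC[C@@H]12 | intermediate (not isolated)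
33 | bis(trimethylammonium) diiodide of 32 | C[N+](C)(C)CC1C(=O)O[C@@H]2[C@@H]3[C@@H](C[C@@]4(O)[C@]3(O)CC[C@]43C(O)C[C@H]4C(=C)CC[C@H]5C(C[N+](C)(C)C)C(=O)O[C@@H]5[C@H]43)C(=C)CC[C@@H]12.[I-].[I-] | intermediate (not isolated)
34 | 3'-deoxo-3'-hydroxy-ainsliadimer A | C=C1C(=O)O[C@@H]2[C@@H]3[C@@H](C[C@@]4(O)[C@]3(O)CC[C@]43C(O)C[C@H]4C(=C)CC[C@H]5C(=C)C(=O)O[C@@H]5[C@H]43)C(=C)CC[C@@H]12 | intermediate
35 | ainsliadimer A | C=C1C(=O)O[C@@H]2[C@@H]3[C@@H](C[C@@]4(O)[C@]3(O)CC[C@]43C(=O)C[C@H]4C(=C)CC[C@H]5C(=C)C(=O)O[C@@H]5[C@H]43)C(=C)CC[C@@H]12 | target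

## Step count and least certain steps

Total step count: 19. Longest linear sequence: 19 steps (1 to 35); 3, 11 and 14 enter without steps of their own.

**Step 8 (key step).** The second conjugate addition to the α-substituted enone may be too slow, so the sequence stalls after one addition; on long reaction times C1 may also epimerize, which loses the kinetic cis relationship. Fallback, from 13 back to 18: dimethyl 2-oxocyclopentane-1,3-dicarboxylate F1, a doubly activated donor, would be added twice to 13 with a catalytic base (K2CO3 in acetone) to give the bis-adduct carrying a methyl ester on C4 and on C4', F2. Krapcho demethoxycarbonylation (LiCl, wet DMSO, 140 °C) would then remove both ring esters and deliver 18.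

**Step 7.** The zinc enolate may add to the enone carbonyl instead of coupling, or zerovalent palladium may ionize the allylic C6–O bond of the lactone. Fallback, from 10 back to 13: Stille coupling of 10 with allyltributylstannane (Pd2(dba)3, AsPh3) would give the 2-allyl enone F3. Oxidative cleavage of the terminal alkene (OsO4 cat., NaIO4) would give the aldehyde F4, Pinnick oxidation the acid F5, and Me3SiCHN2 the methyl ester 13.

**Step 10.** The acylation may revert through attack of the liberated methoxide on the new β-diketone, or cyclization may proceed through the other rotamer and give the wrong face at C4'. Attack of the enolate on the nearby lactone carbonyl is a lesser competitor. Fallback, from 19 back to 20: both esters would be cleaved with Me3SnOH to the diacid F6, and 1,1'-carbonyldiimidazole would give the bis(acyl imidazole) F7. With LiN(SiMe3)2 at −78 °C the C3 enolate is acylated by one acyl imidazole, a leaving group that cannot reopen the diketone, to give the spiro diketone acyl imidazole F8. Methanol with DMAP would then turn the untouched acyl imidazole into the methyl ester 20.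

**Step 11.** The two enolizations may not be site-selective (triflation at C3' after incomplete masking), or deprotonation of the hindered C4–H may be too slow. Fallback, from 20 back to 27, which avoids the enol triflate: Me3SnOH would give the diketone acid F9, and iododecarboxylation (PhI(OAc)2, I2, hν) the diketone iodide F10. SmI2 in THF/HMPA would close ring A by Barbier addition of C2 to the C3 ketone (five-membered; C3' could only give a seven-membered ring) to the tertiary alcohol F11. Syn-dehydration with the Burgess reagent toward the cis C4–H would give 27.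

**Step 14.** Reductive elimination to the strained ring-fusion alkene may be slow, so the alkylzinc is protonated or undergoes β-hydride loss instead of cyclizing. Fallback, from 23 back to 27: intramolecular palladium-catalysed α-alkenylation of the ester enolate (LiN(SiMe3)2, Pd2(dba)3, t-Bu3P) would give the β,γ-unsaturated ester F12. Me3SnOH would give the acid F13, and Barton reductive decarboxylation (N-hydroxypyridine-2-thione ester, t-BuSH, hν) would give 27, with hydrogen delivered to the less substituted end of the allyl radical.

**Step 15.** Osmylation of the hindered tetrasubstituted alkene may be slow, and facial selectivity may be insufficient if C4' is partly epimeric. Fallback, from 27 back to 29: NaBH4 would first reduce the C3' ketone to the homoallylic alcohol F14. Hydrogen-bond-directed dihydroxylation with OsO4·TMEDA at −78 °C, followed by reductive work-up, would then deliver both hydroxyls to the α face, on which the C3' carbinol sits, and give 29.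

## Further compounds

F1 | step 8 | dimethyl 2-oxocyclopentane-1,3-dicarboxylate | COC(=O)C1CCC(C(=O)OC)C1=O
F2 | step 8 | bis-adduct with CO2Me on C4 and C4' (18 with both α-hydrogens replaced by CO2Me; C4/C4' unassigned) | O=C1C(C(=O)OC)(CCC1(C(=O)OC)[C@H]2[C@@H](CC(=O)OC)C(=O)CC[C@H]3CC(=O)O[C@H]23)[C@H]2[C@@H](CC(=O)OC)C(=O)CC[C@H]3CC(=O)O[C@H]23
F3 | step 7 | (3aS,8aS)-7-allyl-3,3a,4,5-tetrahydro-2H-cyclohepta[b]furan-2,6(8aH)-dione | C=CCC1=C[C@H]2OC(=O)C[C@@H]2CCC1=O
F4 | step 7 | 2-[(3aS,8aS)-2,6-dioxo-3,3a,4,5,6,8a-hexahydro-2H-cyclohepta[b]furan-7-yl]acetaldehyde | O=CCC1=C[C@H]2OC(=O)C[C@@H]2CCC1=O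
F5 | step 7 | 2-[(3aS,8aS)-2,6-dioxo-3,3a,4,5,6,8a-hexahydro-2H-cyclohepta[b]furan-7-yl]acetic acid | OC(=O)CC1=C[C@H]2OC(=O)C[C@@H]2CCC1=O
F6 | step 10 | diacid of 19 (both arms CH2CO2H) | O=C1[C@H](CC[C@@H]1[C@H]2[C@@H](CC(=O)O)C4(OCCO4)CC[C@H]3CC(=O)O[C@H]23)[C@H]2[C@@H](CC(=O)O)C4(OCCO4)CC[C@H]3CC(=O)O[C@H]23
F7 | step 10 | bis(acyl imidazole) of F6 | O=C1[C@H](CC[C@@H]1[C@H]2[C@@H](CC(=O)n5ccnc5)C4(OCCO4)CC[C@H]3CC(=O)O[C@H]23)[C@H]2[C@@H](CC(=O)n5ccnc5)C4(OCCO4)CC[C@H]3CC(=O)O[C@H]23
F8 | step 10 | spiro diketone with the unprimed arm as acyl imidazole | O=C1[C@@H]([C@H]2[C@@H](CC(=O)n7ccnc7)C6(OCCO6)CC[C@H]3CC(=O)O[C@H]23)CC[C@]12C(=O)C[C@H]3C4(OCCO4)CC[C@H]5CC(=O)O[C@@H]5[C@H]32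
F9 | step 11 | spiro diketone acid (20 with CH2CO2H arm) | O=C1[C@@H]([C@H]2[C@@H](CC(=O)O)C6(OCCO6)CC[C@H]3CC(=O)O[C@H]23)CC[C@]12C(=O)C[C@H]3C4(OCCO4)CC[C@H]5CC(=O)O[C@@H]5[C@H]32
F10 | step 11 | spiro diketone iodide (20 with CH2I arm) | O=C1[C@@H]([C@H]2[C@@H](CI)C6(OCCO6)CC[C@H]3CC(=O)O[C@H]23)CC[C@]12C(=O)C[C@H]3C4(OCCO4)CC[C@H]5CC(=O)O[C@@H]5[C@H]32
F11 | step 11 | ring-A tertiary alcohol (C2–C3 closed, 3α-OH, 4α-H, 3'-ketone, both ketals) | C1C(=O)O[C@@H]2[C@@H]3[C@@H](C[C@@]4(O)[C@@H]3CC[C@]43C(=O)C[C@H]4C8(OCCO8)CC[C@H]5CC(=O)O[C@@H]5[C@H]43)C8(OCCO8)CC[C@@H]12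
F12 | step 14 | 27 carrying CO2Me on C2 (C2 unassigned) | C1C(=O)O[C@@H]2[C@@H]3[C@@H](C(C(=O)OC)C4=C3CC[C@]45C(=O)C[C@H]6C8(OCCO8)CC[C@H]7CC(=O)O[C@@H]7[C@H]65)C8(OCCO8)CC[C@@H]12
F13 | step 14 | 27 carrying CO2H on C2 (C2 unassigned) | C1C(=O)O[C@@H]2[C@@H]3[C@@H](C(C(=O)O)C4=C3CC[C@]45C(=O)C[C@H]6C8(OCCO8)CC[C@H]7CC(=O)O[C@@H]7[C@H]65)C8(OCCO8)CC[C@@H]12
F14 | step 15 | 3'-alcohol of 27 (C3' unassigned) | C1C(=O)O[C@@H]2[C@@H]3[C@@H](CC4=C3CC[C@]45C(O)C[C@H]6C8(OCCO8)CC[C@H]7CC(=O)O[C@@H]7[C@H]65)C8(OCCO8)CC[C@@H]12
A1 | alternative 1 | 3,4-didehydro-3,4-dideoxy-ainsliadimer A (C3=C4 alkene) | C=C1C(=O)O[C@@H]2[C@@H]3[C@@H](CC4=C3CC[C@]45C(=O)C[C@H]6C(=C)CC[C@H]7C(=C)C(=O)O[C@@H]7[C@H]65)C(=C)CC[C@@H]12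
A2 | alternative 2 | bis(bicyclo[5.3.0]decadiene) acetonide with two allylsilane and two methyl acetate handles | C[Si](C)(C)CC1=C2C[C@]43OC(C)(C)O[C@]3([C@@H]2C=C(CC(=O)OC)CC1)CC[C@]45C(=O)CC6=C(C[Si](C)(C)C)CCC(CC(=O)OC)=C[C@H]65
A3 | alternative 3 | dehydrozaluzanin C | C=C1C(=O)O[C@@H]2[C@@H]3[C@@H](CC(=O)C3=C)C(=C)CC[C@@H]12
A4 | alternative 3 | head-to-head dispiro cyclobutane dimer of A3 | C=C1C(=O)O[C@@H]2[C@@H]3[C@@H](CC(=O)[C@]34CC[C@]45C(=O)C[C@H]6C(=C)CC[C@H]7C(=C)C(=O)O[C@@H]7[C@H]65)C(=C)CC[C@@H]12
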